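**Retrosynthetic overview**
The target is an open-chain 2,3-dimethyl-1,4-diarylbutane. No ring is formed in the route: both benzene rings are bought intact (guaiacyl half from dihydroferulic acid, syringyl half from syringyl alcohol) and carried as benzyl ethers, which are removed last.
Both methyl groups are traced back to CH2OH groups (bis-mesylate, then hydride), and this 1,4-diol to a γ,δ-unsaturated acid (CO2H to CH2OH; propenyl to CH2OH by ozonolysis and reduction).
Enabling feature: the adjacent chain methines C8 and C8′ each carry a methyl carbon (C9, C9′) and an ArCH2. Reading C9 as a former carboxyl carbon and C9′ as a former alkene carbon makes O=C9–C8–C8′–C9′=C the retron of an ester-enolate [3,3] shift. C8–C8′ is therefore cut to the ester of the guaiacyl propanoic acid with a (2S,3E)-5-arylpent-3-en-2-ol.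
One bought stereocentre, the carbinol of (S)-but-3-yn-2-ol, is relayed to both C8 and C8′ in that step. The allylic alcohol comes from a benzyl bromide–alkyne coupling and a trans-selective alkyne reduction.

Key step: step 7

Remark: lignan numbering is used. C7/C8/C9 are the ArCH2, CH and CH3 carbons of the guaiacyl half, and C7′/C8′/C9′ those of the syringyl half. The target is read as (8R,8′S), the unsymmetrical analogue of a meso compound.

**Step 1**
Reactants: 1 3-(4-hydroxy-3-methoxyphenyl)propanoic acid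
Product: 2 3-[4-(benzyloxy)-3-methoxyphenyl]propanoic acid
Conditions: BnBr, KOH, EtOH/H2O, reflux; then aq. HCl
Reagents that add atoms: benzyl bromide, BrCc1ccccc1
Why: Williamson etherification; in aqueous ethanolic KOH the phenoxide is alkylated while the carboxylate stays essentially inert, and any benzyl ester formed is saponified in the same pot.

**Step 2**
Reactants: 3 4-(hydroxymethyl)-2,6-dimethoxyphenol
Product: 4 [4-(benzyloxy)-3,5-dimethoxyphenyl]methanol
Conditions: BnBr, K2CO3, acetone, reflux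
Reagents that add atoms: benzyl bromide, BrCc1ccccc1
Why: Williamson etherification; K2CO3 deprotonates only the phenol, so the benzylic alcohol should remain free.

**Step 3**
Reactants: 4 [4-(benzyloxy)-3,5-dimethoxyphenyl]methanol
Product: 5 2-(benzyloxy)-5-(bromomethyl)-1,3-dimethoxybenzene
Conditions: PBr3, Et2O, 0 °C
Reagents that add atoms: phosphorus tribromide, BrP(Br)Br
Why: Bromination of a primary benzylic alcohol via its phosphite ester should be fast at 0 °C on this electron-rich ring and leave the aryl ethers untouched; the bromide is used crude.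

**Step 4**
Reactants: 5 2-(benzyloxy)-5-(bromomethyl)-1,3-dimethoxybenzene; 6 (S)-but-3-yn-2-ol
Product: 7 (2S)-5-[4-(benzyloxy)-3,5-dimethoxyphenyl]pent-3-yn-2-ol
Conditions: CuI (0.5 equiv), Cs2CO3, MeCN, rt → 40 °C
Reagents that add atoms: none
Why: Copper-mediated sp–sp3 coupling of a terminal alkyne with a benzylic halide; the monovalent copper acetylide formed under carbonate base is benzylated at carbon, the free secondary hydroxyl is tolerated and the carbinol stereocentre is not involved.

**Step 5**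
Reactants: 7 (2S)-5-[4-(benzyloxy)-3,5-dimethoxyphenyl]pent-3-yn-2-ol
Product: 8 (2S,3E)-5-[4-(benzyloxy)-3,5-dimethoxyphenyl]pent-3-en-2-ol
Conditions: NaAlH2(OCH2CH2OCH3)2, THF, 0 °C → rt; aq. KNaC4H4O6
Reagents that add atoms: none
Why: Hydroxyl-directed trans-hydroalumination of a propargylic alcohol followed by protonolysis should give only the E-alkene; the stereocentre is untouched.

**Step 6**
Reactants: 2 3-[4-(benzyloxy)-3-methoxyphenyl]propanoic acid; 8 (2S,3E)-5-[4-(benzyloxy)-3,5-dimethoxyphenyl]pent-3-en-2-ol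
Product: 9 (2S,3E)-5-[4-(benzyloxy)-3,5-dimethoxyphenyl]pent-3-en-2-yl 3-[4-(benzyloxy)-3-methoxyphenyl]propanoate
Conditions: DCC, DMAP (cat.), CH2Cl2, 0 °C → rt
Reagents that add atoms: none
Why: Steglich esterification acylates the alcohol oxygen without breaking the carbinol C–O bond, so configuration and alkene position are retained.

**Step 7**
Reactants: 9 (2S,3E)-5-[4-(benzyloxy)-3,5-dimethoxyphenyl]pent-3-en-2-yl 3-[4-(benzyloxy)-3-methoxyphenyl]propanoate
Product: 13 (2R,3R,4E)-2-[4-(benzyloxy)-3-methoxybenzyl]-3-[4-(benzyloxy)-3,5-dimethoxybenzyl]hex-4-enoic acid, via lithium enolate 10 (not isolated), via silyl ketene acetal 11 (not isolated), via silyl ester 12 (not isolated)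
Conditions: LiN(i-Pr)2, THF, −78 °C; Me3SiCl/Et3N, −78 °C → rt, then 60 °C; aq. HCl
Reagents that add atoms: lithium diisopropylamide, [Li+].CC(C)[N-]C(C)C (lithium stands in 10 only); chlorotrimethylsilane, C[Si](C)(C)Cl (its Me3Si group stands in 11 and 12 and is lost on work-up)
Why: LiN(i-Pr)2 in THF without a dipolar additive should remove an ester α-proton through the closed six-membered deprotonation transition state and give the E(O) lithium enolate 10 (ArCH2 trans to OLi), which Me3SiCl traps as the (E)-silyl ketene acetal 11; on warming, 11 should undergo a concerted, suprafacial [3,3]-sigmatropic shift that makes the C8–C8′ bond and breaks the allylic C–O bond, and the silyl ester 12 is hydrolysed on work-up. The closest known reaction type is the Ireland–Claisen rearrangement of (E)-allylic esters of enantiopure secondary alcohols with 1,3-chirality transfer. No ring is closed; only the six-membered chair transition state (C8, the ketene acetal carbon, O, the carbinol carbon and the two alkene carbons) is passed. C8′ is controlled by the (S)-carbinol centre, whose methyl group stays equatorial on the chair so that C8 is delivered to a single face of the E-alkene while the old centre is converted into the new E-alkene; C8 is controlled by the E geometry of the ketene acetal on the same chair, which gives the 2,3-anti (2R,3R) acid that maps onto the (8R,8′S) target. The step needs E-selective enolisation, chair over boat, and α-deprotonation in preference to metalation of the ArCH2–CH=CH methylene; these are secured by the additive-free lithium amide at −78 °C, by the acyclic E-disubstituted allyl unit, and by the carbonyl-assisted, much faster deprotonation of the ester compared with the weaker hydrocarbon acid.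

**Step 8**
Reactants: 13 (2R,3R,4E)-2-[4-(benzyloxy)-3-methoxybenzyl]-3-[4-(benzyloxy)-3,5-dimethoxybenzyl]hex-4-enoic acid
Product: 14 (2R,3R,4E)-2-[4-(benzyloxy)-3-methoxybenzyl]-3-[4-(benzyloxy)-3,5-dimethoxybenzyl]hex-4-en-1-ol
Conditions: LiAlH4, THF, 0 °C → rt
Reagents that add atoms: none
Why: LiAlH4 reduction of a carboxylic acid to the primary alcohol; the α-centre cannot epimerise at the carboxylate stage, and the isolated alkene and the benzyl ethers are inert.

**Step 9**
Reactants: 14 (2R,3R,4E)-2-[4-(benzyloxy)-3-methoxybenzyl]-3-[4-(benzyloxy)-3,5-dimethoxybenzyl]hex-4-en-1-ol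
Product: 16 (2R,3S)-2-[4-(benzyloxy)-3-methoxybenzyl]-3-[4-(benzyloxy)-3,5-dimethoxybenzyl]butane-1,4-diol, via hydroxy aldehyde 15 (not isolated)
Conditions: O3, CH2Cl2/MeOH, −78 °C (Sudan Red 7B end point); then NaBH4, −78 °C → rt
Reagents that add atoms: ozone, [O-][O+]=O
Why: Ozonolysis (Criegee mechanism) with reductive work-up; the only alkene should react far faster than the alkoxyarenes when the end point is shown by the dye, and the peroxidic cleavage products are reduced through hydroxy aldehyde 15 (present largely as its lactol) to the diol before the adjacent centre can epimerise.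

**Step 10**
Reactants: 16 (2R,3S)-2-[4-(benzyloxy)-3-methoxybenzyl]-3-[4-(benzyloxy)-3,5-dimethoxybenzyl]butane-1,4-diol
Product: 17 (2R,3S)-2-[4-(benzyloxy)-3-methoxybenzyl]-3-[4-(benzyloxy)-3,5-dimethoxybenzyl]butane-1,4-diyl dimethanesulfonate
Conditions: MsCl, Et3N, CH2Cl2, −10 °C
Reagents that add atoms: methanesulfonyl chloride, CS(=O)(=O)Cl
Why: Sulfonylation through the sulfene should convert both primary alcohols at low temperature faster than the mono-mesylate can close to a tetrahydrofuran.

**Step 11**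
Reactants: 17 (2R,3S)-2-[4-(benzyloxy)-3-methoxybenzyl]-3-[4-(benzyloxy)-3,5-dimethoxybenzyl]butane-1,4-diyl dimethanesulfonate
Product: 18 2-(benzyloxy)-5-{(2S,3R)-4-[4-(benzyloxy)-3-methoxyphenyl]-2,3-dimethylbutyl}-1,3-dimethoxybenzene
Conditions: LiBHEt3, THF, 0 °C → rt
Reagents that add atoms: none
Why: SN2 displacement of primary sulfonates by the strongly nucleophilic hydride LiBHEt3, which favours attack at carbon over sulfur, should turn both CH2OMs groups into CH3; the stereocentres are not involved.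

**Step 12**
Reactants: 18 2-(benzyloxy)-5-{(2S,3R)-4-[4-(benzyloxy)-3-methoxyphenyl]-2,3-dimethylbutyl}-1,3-dimethoxybenzene
Product: 19 4-[(2S,3R)-4-(4-hydroxy-3-methoxyphenyl)-2,3-dimethylbutyl]-2,6-dimethoxyphenol
Conditions: H2 (1 atm), 10% Pd/C, EtOAc/EtOH, rt
Reagents that add atoms: none
Why: Hydrogenolysis of the two aryl benzyl ethers over Pd/C; nothing else in 18 is reducible and the stereocentres are unaffected.

Any 2,3-syn isomer arising from residual Z(O) enolate in step 7 should be removed by chromatography at 14 or 16.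

**Compound list**
1 | 3-(4-hydroxy-3-methoxyphenyl)propanoic acid (dihydroferulic acid) | COc1cc(CCC(=O)O)ccc1O | starting material
2 | 3-[4-(benzyloxy)-3-methoxyphenyl]propanoic acid | COc1cc(CCC(=O)O)ccc1OCc1ccccc1 | intermediate
3 | 4-(hydroxymethyl)-2,6-dimethoxyphenol (syringyl alcohol) | COc1cc(CO)cc(OC)c1O | starting material
4 | [4-(benzyloxy)-3,5-dimethoxyphenyl]methanol | COc1cc(CO)cc(OC)c1OCc1ccccc1 | intermediate
5 | 2-(benzyloxy)-5-(bromomethyl)-1,3-dimethoxybenzene | COc1cc(CBr)cc(OC)c1OCc1ccccc1 | intermediate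
6 | (S)-but-3-yn-2-ol | C[C@H](O)C#C | starting material
7 | (2S)-5-[4-(benzyloxy)-3,5-dimethoxyphenyl]pent-3-yn-2-ol | C[C@H](O)C#CCc1cc(OC)c(OCc2ccccc2)c(OC)c1 | intermediate
8 | (2S,3E)-5-[4-(benzyloxy)-3,5-dimethoxyphenyl]pent-3-en-2-ol | C[C@H](O)/C=C/Cc1cc(OC)c(OCc2ccccc2)c(OC)c1 | intermediate
9 | (2S,3E)-5-[4-(benzyloxy)-3,5-dimethoxyphenyl]pent-3-en-2-yl 3-[4-(benzyloxy)-3-methoxyphenyl]propanoate | C[C@H](OC(=O)CCc1ccc(OCc2ccccc2)c(OC)c1)/C=C/Cc1cc(OC)c(OCc2ccccc2)c(OC)c1 | intermediate
10 | E(O) lithium enolate of 9 (ArCH2 trans to OLi) | [Li+].C[C@H](O/C([O-])=C\Cc1ccc(OCc2ccccc2)c(OC)c1)/C=C/Cc1cc(OC)c(OCc2ccccc2)c(OC)c1 | intermediate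
11 | (E)-trimethylsilyl ketene acetal of 9 (ArCH2 cis to the allylic oxygen) | C[C@H](O/C(O[Si](C)(C)C)=C\Cc1ccc(OCc2ccccc2)c(OC)c1)/C=C/Cc1cc(OC)c(OCc2ccccc2)c(OC)c1 | intermediate
12 | trimethylsilyl (2R,3R,4E)-2-[4-(benzyloxy)-3-methoxybenzyl]-3-[4-(benzyloxy)-3,5-dimethoxybenzyl]hex-4-enoate | C[Si](C)(C)OC(=O)[C@H](Cc1ccc(OCc2ccccc2)c(OC)c1)[C@H](Cc1cc(OC)c(OCc2ccccc2)c(OC)c1)/C=C/C | intermediate
13 | (2R,3R,4E)-2-[4-(benzyloxy)-3-methoxybenzyl]-3-[4-(benzyloxy)-3,5-dimethoxybenzyl]hex-4-enoic acid | OC(=O)[C@H](Cc1ccc(OCc2ccccc2)c(OC)c1)[C@H](Cc1cc(OC)c(OCc2ccccc2)c(OC)c1)/C=C/C | intermediate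
14 | (2R,3R,4E)-2-[4-(benzyloxy)-3-methoxybenzyl]-3-[4-(benzyloxy)-3,5-dimethoxybenzyl]hex-4-en-1-ol | OC[C@H](Cc1ccc(OCc2ccccc2)c(OC)c1)[C@H](Cc1cc(OC)c(OCc2ccccc2)c(OC)c1)/C=C/C | intermediate
15 | (2S,3R)-3-[4-(benzyloxy)-3-methoxybenzyl]-2-[4-(benzyloxy)-3,5-dimethoxybenzyl]-4-hydroxybutanal | OC[C@H](Cc1ccc(OCc2ccccc2)c(OC)c1)[C@H](Cc1cc(OC)c(OCc2ccccc2)c(OC)c1)C=O | intermediate
16 | (2R,3S)-2-[4-(benzyloxy)-3-methoxybenzyl]-3-[4-(benzyloxy)-3,5-dimethoxybenzyl]butane-1,4-diol | OC[C@H](Cc1ccc(OCc2ccccc2)c(OC)c1)[C@H](Cc1cc(OC)c(OCc2ccccc2)c(OC)c1)CO | intermediate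
17 | (2R,3S)-2-[4-(benzyloxy)-3-methoxybenzyl]-3-[4-(benzyloxy)-3,5-dimethoxybenzyl]butane-1,4-diyl dimethanesulfonate | CS(=O)(=O)OC[C@H](Cc1ccc(OCc2ccccc2)c(OC)c1)[C@H](Cc1cc(OC)c(OCc2ccccc2)c(OC)c1)COS(C)(=O)=O | intermediate
18 | 2-(benzyloxy)-5-{(2S,3R)-4-[4-(benzyloxy)-3-methoxyphenyl]-2,3-dimethylbutyl}-1,3-dimethoxybenzene | C[C@H](Cc1ccc(OCc2ccccc2)c(OC)c1)[C@H](Cc1cc(OC)c(OCc2ccccc2)c(OC)c1)C | intermediate
19 | 4-[(2S,3R)-4-(4-hydroxy-3-methoxyphenyl)-2,3-dimethylbutyl]-2,6-dimethoxyphenol | COc1cc(C[C@@H](C)[C@@H](C)Cc2cc(OC)c(O)c(OC)c2)ccc1O | target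

**Totals**
Total step count: 12.
Longest linear sequence: 11 steps (steps 2 to 12, from 3 to 19).

**Steps most likely to fail**

Step 7. Enolisation of this β-aryl ester may be less E-selective than needed, which would erode the anti to syn ratio and set C8 with poor control; metalation elsewhere would lower conversion. The fallback sets out from 8 and comes back at 14. It separates the two tasks: the C8–C8′ bond and C8′ are made by a rearrangement that involves no enolate geometry, and C8 is then set by an auxiliary.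
- Alcohol 8 would be heated with triethyl orthoacetate and catalytic propanoic acid (Johnson–Claisen rearrangement, same chair and same chirality transfer) to give ethyl (3S,4E)-3-[4-(benzyloxy)-3,5-dimethoxybenzyl]hex-4-enoate F1.
- Saponification with LiOH in THF/H2O should give (3S,4E)-3-[4-(benzyloxy)-3,5-dimethoxybenzyl]hex-4-enoic acid F2.
- DCC/DMAP coupling with (R)-4-benzyl-1,3-oxazolidin-2-one should give (4R)-4-benzyl-3-{(3S,4E)-3-[4-(benzyloxy)-3,5-dimethoxybenzyl]hex-4-enoyl}-1,3-oxazolidin-2-one F3.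
- The sodium enolate of F3 (NaN(SiMe3)2, THF, −78 °C) would be alkylated with 1-(benzyloxy)-4-(bromomethyl)-2-methoxybenzene F4, itself made from commercial [4-(benzyloxy)-3-methoxyphenyl]methanol and PBr3. This Evans alkylation, with attack anti to the ring benzyl group, should give (4R)-4-benzyl-3-{(2R,3R,4E)-2-[4-(benzyloxy)-3-methoxybenzyl]-3-[4-(benzyloxy)-3,5-dimethoxybenzyl]hex-4-enoyl}-1,3-oxazolidin-2-one F5.
- Reductive removal of the auxiliary with LiBH4 in wet THF should give 14.

Step 11. Hydride may attack sulfur in one sulfonate and unmask an alkoxide, which would close onto the second sulfonate to a 3,4-disubstituted tetrahydrofuran instead of giving two methyl groups. The fallback sets out from 17 and comes back at 19. Finkelstein exchange (NaI, butanone, reflux) would give (2R,3S)-2-[4-(benzyloxy)-3-methoxybenzyl]-3-[4-(benzyloxy)-3,5-dimethoxybenzyl]-1,4-diiodobutane F6, in which no alkoxide can arise. Hydrogenolysis (H2, Pd/C, Et3N, EtOAc/MeOH) should then cleave both C–I bonds and both benzyl ethers in one operation and give 19 directly.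

Step 4. Carbonate base may isomerise the skipped aryl alkyne to an allene, or the coupling may stall while the electron-rich benzylic bromide solvolyses. The fallback sets out from 6 (and uses 5) and comes back at 8, so that step 5 is not needed. Copper-catalysed anti-Markovnikov protoboration of 6 (CuCl, Xantphos, NaOt-Bu cat., bis(pinacolato)diboron, MeOH, THF) would give (2S,3E)-4-(4,4,5,5-tetramethyl-1,3,2-dioxaborolan-2-yl)but-3-en-2-ol F7, with the E geometry fixed by syn addition. Suzuki–Miyaura sp3–sp2 coupling of F7 with bromide 5 (PdCl2(dppf), K3PO4, THF/H2O, 60 °C) should give 8 without any alkyne intermediate.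

**Further compounds**
F1 | step 7 | ethyl (3S,4E)-3-[4-(benzyloxy)-3,5-dimethoxybenzyl]hex-4-enoate | CCOC(=O)C[C@H](Cc1cc(OC)c(OCc2ccccc2)c(OC)c1)/C=C/C
F2 | step 7 | (3S,4E)-3-[4-(benzyloxy)-3,5-dimethoxybenzyl]hex-4-enoic acid | OC(=O)C[C@H](Cc1cc(OC)c(OCc2ccccc2)c(OC)c1)/C=C/C
F3 | step 7 | (4R)-4-benzyl-3-{(3S,4E)-3-[4-(benzyloxy)-3,5-dimethoxybenzyl]hex-4-enoyl}-1,3-oxazolidin-2-one | O=C1OC[C@@H](Cc2ccccc2)N1C(=O)C[C@H](Cc1cc(OC)c(OCc2ccccc2)c(OC)c1)/C=C/C
F4 | step 7 | 1-(benzyloxy)-4-(bromomethyl)-2-methoxybenzene | COc1cc(CBr)ccc1OCc1ccccc1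
F5 | step 7 | (4R)-4-benzyl-3-{(2R,3R,4E)-2-[4-(benzyloxy)-3-methoxybenzyl]-3-[4-(benzyloxy)-3,5-dimethoxybenzyl]hex-4-enoyl}-1,3-oxazolidin-2-one | O=C1OC[C@@H](Cc2ccccc2)N1C(=O)[C@H](Cc1ccc(OCc2ccccc2)c(OC)c1)[C@H](Cc1cc(OC)c(OCc2ccccc2)c(OC)c1)/C=C/C
F6 | step 11 | (2R,3S)-2-[4-(benzyloxy)-3-methoxybenzyl]-3-[4-(benzyloxy)-3,5-dimethoxybenzyl]-1,4-diiodobutane | IC[C@H](Cc1ccc(OCc2ccccc2)c(OC)c1)[C@H](Cc1cc(OC)c(OCc2ccccc2)c(OC)c1)CI
F7 | step 4 | (2S,3E)-4-(4,4,5,5-tetramethyl-1,3,2-dioxaborolan-2-yl)but-3-en-2-ol | C[C@H](O)/C=C/B1OC(C)(C)C(C)(C)O1
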